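Cuts: the ring A phenol goes back to an aryl pivalate and the two CH2OH groups to two (−)-menthyl esters. Then C2–C3 and C4–C5 of the oxolane are cut together, then the oxirane oxygen, and last the stilbene C=C.
Enabling feature: the oxolane is all-trans (2R,3S,4S,5R). C2–O1–C5, with ring A (4-hydroxy-3,5-dimethoxyphenyl) on C2 and ring B (3,4,5-trimethoxyphenyl) on C5, is a 1,3-diaryl carbonyl ylide. Trans C3–C4 with its two exocyclic carbons is a fumarate.
Forward order: ring A aldehyde and ring B benzylphosphonium salt give the cis-stilbene, then the cis-oxirane (a three-membered ring that stores the ylide). One (3+2) step closes the oxolane, the only non-aromatic ring of the target, and one hydride reduction finishes.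
Stereochemistry: 2,5-trans comes from conrotatory opening of the cis-oxirane, 3,4-trans from the E alkene, and 2,3/4,5-trans from the less crowded transition state. The absolute configuration comes from the fumarate face and is secured by separating the diastereomeric dimenthyl esters.

Key step: step 5

Assumption: the sense of the small facial preference of (−)-menthyl esters in an uncatalysed dipolar cycloaddition cannot be foretold. The wanted adduct is therefore taken to be at least one of two separable all-trans diastereomers, and its configuration is to be confirmed by X-ray analysis with the menthyl centres as internal reference.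

Step 1
Reactants: 1 syringaldehyde (4-hydroxy-3,5-dimethoxybenzaldehyde)
Product: 2 4-formyl-2,6-dimethoxyphenyl pivalate
Conditions: PivCl, Et3N, DMAP (cat.), CH2Cl2, 0 °C → rt
Reagents that add atoms: pivaloyl chloride, CC(C)(C)C(=O)Cl
Why: DMAP-catalysed O-acylation of a phenol overcomes the two flanking methoxy groups, and the pivalate shields the phenol from base and oxidant, lowers the donor power of ring A and is removed without an extra step in the final hydride reduction.

Step 2
Reactants: 3 3,4,5-trimethoxybenzyl chloride
Product: 4 triphenyl(3,4,5-trimethoxybenzyl)phosphonium chloride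
Conditions: PPh3, toluene, reflux
Reagents that add atoms: triphenylphosphine, c1ccc(cc1)P(c1ccccc1)c1ccccc1
Why: SN2 quaternisation of PPh3 by a reactive benzylic chloride should proceed cleanly, and the salt should crystallise from the hot toluene.

Step 3
Reactants: 4 triphenyl(3,4,5-trimethoxybenzyl)phosphonium chloride; 2 4-formyl-2,6-dimethoxyphenyl pivalate
Product: 6 2,6-dimethoxy-4-[(Z)-2-(3,4,5-trimethoxyphenyl)ethenyl]phenyl pivalate (cis-stilbene), via benzylidenephosphorane 5 (not isolated)
Conditions: 4 (1.1 equiv), NaN(SiMe3)2 (1.05 equiv), THF, −78 → 0 °C; then 2, −78 °C → rt; chromatography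
Reagents that add atoms: none
Why: A Wittig olefination under lithium-free kinetic control passes through the cis-oxaphosphetane and should favour the Z alkene (well precedented for polymethoxylated cis-stilbenes; the E isomer is removed by chromatography), and the hindered pivalate is not attacked by the semi-stabilised ylide in the cold.

Step 4
Reactants: 6 cis-stilbene
Product: 7 rac-cis-oxirane, 2,6-dimethoxy-4-[(2R*,3S*)-3-(3,4,5-trimethoxyphenyl)oxiran-2-yl]phenyl pivalate (both aryl groups on the same face)
Conditions: dimethyldioxirane (dried solution in acetone, prepared separately, 1.2 equiv), CH2Cl2, −20 → 0 °C; evaporation; short plug of basic Al2O3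
Reagents that add atoms: dimethyldioxirane, CC1(C)OO1
Why: Dioxirane epoxidation is a concerted syn oxygen transfer that carries the Z geometry into the cis relation of the two new stereocentres (racemic, which is harmless because step 5 flattens both), and the neutral medium with acetone as the only by-product spares the acid-labile benzylic oxirane.

Step 5
Reactants: 7 rac-cis-oxirane; 8 di-(−)-menthyl fumarate, bis[(1R,2S,5R)-2-isopropyl-5-methylcyclohexyl] (E)-but-2-enedioate
Product: 10 bis[(1R,2S,5R)-menthyl] (2R,3R,4R,5R)-2-[3,5-dimethoxy-4-(pivaloyloxy)phenyl]-5-(3,4,5-trimethoxyphenyl)oxolane-3,4-dicarboxylate (all-trans), via S-shaped carbonyl ylide 9 (not isolated)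
Conditions: 8 (5 equiv, about 1 M), 2,6-di-tert-butyl-4-methylpyridine (5 mol%), 2,6-di-tert-butyl-4-methylphenol (cat.), mesitylene, base-washed sealed tube, Ar, 175 °C; chromatography, then recrystallisation
Reagents that add atoms: none
Why: Heat breaks the strained, doubly benzylic C–C bond of 7 by thermally allowed conrotatory electrocyclic opening, which turns the cis-oxirane (both of its stereocentres are erased, so the racemate serves) into the planar S-shaped four-electron ylide 9, and 9 adds suprafacially to the electron-poor alkene of 8 in a concerted (4s+2s) 1,3-dipolar cycloaddition governed by the high-lying ylide HOMO and the fumarate LUMO. The closest known reaction type is the thermal carbonyl ylide cycloaddition of aryl-substituted oxiranes to fumarates and maleates. The oxolane closes in intermolecular (3+2) mode, C2–O1–C5 being the three-atom and C3–C4 the two-atom component, with C2–C3 and C4–C5 formed in the same event. C2 and C5 become trans because 9 carries one aryl group exo and the other endo (both senses of conrotation give such a ylide and, 8 being C2-symmetric, the same adduct), C3 and C4 stay trans because the E geometry of 8 is retained, and the 2,3- and 4,5-trans relations follow from the orientation in which each aryl group lies over an alkene hydrogen instead of an ester group. The absolute configuration depends only on the alkene face: attack on the Si,Si face of 8 gives the (3R,4R) series and hence 10; the menthyl groups should bias this choice only slightly at 175 °C, but they turn the two all-trans adducts into diastereomers, so that 10 is secured as a single stereoisomer by chromatography and recrystallisation. The step needs C–C instead of C–O cleavage, which the apolar medium, the acid scavenger and the acyloxy-tempered ring A favour, and trapping that outruns rotation of 9 into the W-shaped form, which the large excess of concentrated 8 provides.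

Step 6
Reactants: 10 all-trans dimenthyl oxolane-3,4-dicarboxylate
Product: 11 [(2R,3S,4S,5R)-2-(4-hydroxy-3,5-dimethoxyphenyl)-5-(3,4,5-trimethoxyphenyl)oxolane-3,4-diyl]dimethanol (target)
Conditions: LiAlH4 (5 equiv), THF, 0 °C → rt; aq. potassium sodium tartrate, brought to about pH 6–7 with NaH2PO4
Reagents that add atoms: none
Why: LiAlH4 ester reduction turns both menthyl esters into the C3 and C4 hydroxymethyl groups and cleaves the aryl pivalate in the same operation, no stereocentre is touched (the change from 3R,4R to 3S,4S reflects ligand priorities only), and neither acid nor hydrogenolysis, both of which endanger the two benzylic C–O bonds of the ring, is needed.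

Compound list
1 | syringaldehyde | COc1cc(C=O)cc(OC)c1O | starting material
2 | 4-formyl-2,6-dimethoxyphenyl pivalate | COc1cc(C=O)cc(OC)c1OC(=O)C(C)(C)C | intermediate
3 | 3,4,5-trimethoxybenzyl chloride | COc1cc(CCl)cc(OC)c1OC | starting material
4 | triphenyl(3,4,5-trimethoxybenzyl)phosphonium chloride | COc1cc(C[P+](c2ccccc2)(c2ccccc2)c2ccccc2)cc(OC)c1OC.[Cl-] | intermediate
5 | triphenyl(3,4,5-trimethoxybenzylidene)phosphorane | COc1cc(C=P(c2ccccc2)(c2ccccc2)c2ccccc2)cc(OC)c1OC | intermediate
6 | 2,6-dimethoxy-4-[(Z)-2-(3,4,5-trimethoxyphenyl)ethenyl]phenyl pivalate | COc1cc(/C=C\c2cc(OC)c(OC)c(OC)c2)cc(OC)c1OC(=O)C(C)(C)C | intermediate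
7 | rac-cis-2-[3,5-dimethoxy-4-(pivaloyloxy)phenyl]-3-(3,4,5-trimethoxyphenyl)oxirane (racemate, the 2R,3S enantiomer drawn) | O1[C@@H](c2cc(OC)c(OC)c(OC)c2)[C@H]1c3cc(OC)c(OC(=O)C(C)(C)C)c(OC)c3 | intermediate
8 | di-(−)-menthyl fumarate | CC(C)[C@@H]1CC[C@@H](C)C[C@H]1OC(=O)/C=C/C(=O)O[C@@H]2C[C@H](C)CC[C@H]2C(C)C | starting material
9 | S-shaped 1,3-diaryl carbonyl ylide (planar; ring A exo and ring B endo drawn, the exo/endo-interchanged form arises as well) | COc1cc(/C=[O+]/[CH-]c2cc(OC)c(OC)c(OC)c2)cc(OC)c1OC(=O)C(C)(C)C | intermediate
10 | bis[(1R,2S,5R)-menthyl] (2R,3R,4R,5R)-2-[3,5-dimethoxy-4-(pivaloyloxy)phenyl]-5-(3,4,5-trimethoxyphenyl)oxolane-3,4-dicarboxylate | COc1cc([C@@H]2O[C@@H](c3cc(OC)c(OC)c(OC)c3)[C@H](C(=O)O[C@@H]4C[C@H](C)CC[C@H]4C(C)C)[C@H]2C(=O)O[C@@H]5C[C@H](C)CC[C@H]5C(C)C)cc(OC)c1OC(=O)C(C)(C)C | intermediate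
11 | [(2R,3S,4S,5R)-2-(4-hydroxy-3,5-dimethoxyphenyl)-5-(3,4,5-trimethoxyphenyl)oxolane-3,4-diyl]dimethanol | COc1cc([C@@H]2O[C@@H](c3cc(OC)c(OC)c(OC)c3)[C@H](CO)[C@H]2CO)cc(OC)c1O | target

Total step count: 6. Longest linear sequence: 5 (steps 1, 3, 4, 5, 6, or equally steps 2, 3, 4, 5, 6).

Steps most likely to fail

Step 5. Three things may go wrong at the temperature required.
- Heterolysis of a benzylic C–O bond followed by a 1,2-shift (Meinwald-type rearrangement) may outrun C–C cleavage.
- Rotation within the ylide may leak into the W-shaped form and so into the 2,5-cis series.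
- The weak facial bias costs material.

Acid equilibration of a benzylic centre is not relied on for repair. A cation at C2 or C5 would be captured irreversibly by the other, strongly activated aryl ring.

The fallback reaches the same ylide without heat, from the other oxirane diastereomer. It sets out from 3 and 2 and rejoins the route at 10.
- Chloride 3 alkylates tetrahydrothiophene to give 1-(3,4,5-trimethoxybenzyl)thiolan-1-ium chloride F1.
- Cs2CO3 in dry MeCN converts this salt into the sulfonium benzylide F2.
- This ylide adds to 2 and closes in a Corey–Chaykovsky-type epoxidation to the rac-trans-oxirane F3. Reversible betaine formation favours trans.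
- Direct irradiation of this oxirane (254 nm, quartz, MeCN, −30 °C) with excess 8 opens the C–C bond from the excited state in the disrotatory sense.
- For a trans-oxirane this opening again delivers the S-shaped ylide 9, and the dark cycloaddition with 8 gives 10.

The cold medium removes thermal C–O rupture, slows ylide rotation and gives the auxiliary a larger say. The blocked ortho and para positions of ring A leave a photo-Fries shift of the pivaloyl group no acceptor site.

Step 4. The dioxirane may over-oxidise the methoxylated rings, and acid or the adsorbent may open a C–O bond of the benzylic oxirane during isolation. The fallback builds the cis-oxirane by C–O ring closure instead of alkene oxidation. It sets out from 6 (the E isomer left over from step 3 can be fed in as well) and returns at 7.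
- Catalytic I2 in refluxing toluene isomerises the alkene to the (E)-stilbene F4.
- Syn-dihydroxylation with OsO4 (cat.) and N-methylmorpholine N-oxide in acetone–water gives the rac-threo-diol F5.
- Mitsunobu cyclodehydration (PPh3, DIAD, THF, 0 °C) closes the ring with inversion at one benzylic carbon, which turns a threo diol into the cis-oxirane 7 under neutral conditions.

Step 3. Semi-stabilised benzylides show only a moderate kinetic preference, so erosion of Z selectivity and a laborious E/Z separation are the likely problems. The fallback fixes the geometry by a condensation–decarboxylation sequence. It sets out from 2 and returns at 6.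
- Perkin condensation of 2 with commercial 3,4,5-trimethoxyphenylacetic acid (Ac2O, Et3N, 120 °C) should give (E)-3-[3,5-dimethoxy-4-(pivaloyloxy)phenyl]-2-(3,4,5-trimethoxyphenyl)prop-2-enoic acid F6, in which the two aryl groups are cis.
- Protodecarboxylation with Cu powder in quinoline at 200 °C replaces CO2H by H with retention and gives 6.

Further compounds
F1 | step 5 | 1-(3,4,5-trimethoxybenzyl)thiolan-1-ium chloride | COc1cc(C[S+]2CCCC2)cc(OC)c1OC.[Cl-]
F2 | step 5 | thiolanium (3,4,5-trimethoxyphenyl)methanide (sulfonium benzylide) | COc1cc([CH-][S+]2CCCC2)cc(OC)c1OC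
F3 | step 5 | rac-trans-2-[3,5-dimethoxy-4-(pivaloyloxy)phenyl]-3-(3,4,5-trimethoxyphenyl)oxirane (racemate, one enantiomer drawn) | O1[C@@H](c2cc(OC)c(OC)c(OC)c2)[C@@H]1c3cc(OC)c(OC(=O)C(C)(C)C)c(OC)c3
F4 | step 4 | 2,6-dimethoxy-4-[(E)-2-(3,4,5-trimethoxyphenyl)ethenyl]phenyl pivalate | COc1cc(/C=C/c2cc(OC)c(OC)c(OC)c2)cc(OC)c1OC(=O)C(C)(C)C
F5 | step 4 | rac-threo-(1R*,2R*)-1-[3,5-dimethoxy-4-(pivaloyloxy)phenyl]-2-(3,4,5-trimethoxyphenyl)ethane-1,2-diol (racemate, the R,R enantiomer drawn) | O[C@H](c1cc(OC)c(OC)c(OC)c1)[C@H](O)c1cc(OC)c(OC(=O)C(C)(C)C)c(OC)c1
F6 | step 3 | (E)-3-[3,5-dimethoxy-4-(pivaloyloxy)phenyl]-2-(3,4,5-trimethoxyphenyl)prop-2-enoic acid | OC(=O)/C(c1cc(OC)c(OC)c(OC)c1)=C/c1cc(OC)c(OC(=O)C(C)(C)C)c(OC)c1
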